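**Plan**

1. Each half is numbered as a naphthalene: C1 OH, C2 acetyl, C3 methyl, C4 biaryl carbon, C6 and C8 OH; ring A = C1–C4 with C4a and C8a, ring B = C4a, C5–C8, C8a. These locants are used in the text and differ from those of the systematic names.
2. Enabling feature: ring B carries oxygen on C6 and C8, the pattern left when a 1,3-dioxygenated butadiene adds across C4a=C8a and aromatizes. The 4,4'-binaphthol is the reduced form of an extended quinone whose two ring A dienones offer these C4a=C8a bonds as dienophiles.
3. Retrosynthesis: the binaphthol is taken back to the binaphthylidene dione. The bonds C4a–C5 and C8a–C8 of both halves are then cut together, giving a dibromodiphenoquinone and two molecules of a bis(silyloxy) diene. The central C4–C4' bond is cut last, giving an aryl iodide and the aryl boronate made from it.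
4. Forward: C4–C4' is made first by cross-coupling of the iodide and the boronate of the same ring A unit, bromine is placed on C8a, the biphenol is oxidized, both rings B close in one operation, and dithionite sets the final oxidation level.
5. Stereochemistry: the target has no stereocentre. The stereocentres of the cycloadducts are erased on aromatization, and the hindered biaryl axis arises racemic in the last step.

Key step: step 8

Assumption: the target SMILES fixes no configuration at the 4,4' axis, so the racemic atropisomer is made.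

**Route**

Step 1
Reactants: 1 1-(2-hydroxy-6-methylphenyl)ethan-1-one
Product: 2 1-(6-hydroxy-3-iodo-2-methylphenyl)ethan-1-one
Conditions: NIS, TsOH·H2O (cat.), MeCN, 0 °C to rt
Reagents that add atoms: N-iodosuccinimide, O=C1CCC(=O)N1I
Why: Electrophilic aromatic iodination of a phenol goes para to the hydroxyl group, here the position that is also ortho to methyl and meta to acetyl, as in the para halogenation of 3-methylphenol.

Step 2
Reactants: 2 1-(6-hydroxy-3-iodo-2-methylphenyl)ethan-1-one
Product: 3 1-[6-hydroxy-2-methyl-3-(4,4,5,5-tetramethyl-1,3,2-dioxaborolan-2-yl)phenyl]ethan-1-one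
Conditions: B2pin2 (1.2 equiv), Pd(dppf)Cl2 (3 mol %), KOAc (3 equiv), 1,4-dioxane, 85 °C
Reagents that add atoms: bis(pinacolato)diboron, CC1(C)OB(OC1(C)C)B1OC(C)(C)C(C)(C)O1
Why: Miyaura borylation of an aryl iodide with the weak base KOAc stops at the pinacol boronate, because acetate does not promote its onward coupling, and free phenols and aryl ketones are tolerated.

Step 3
Reactants: 2 1-(6-hydroxy-3-iodo-2-methylphenyl)ethan-1-one; 3 1-[6-hydroxy-2-methyl-3-(4,4,5,5-tetramethyl-1,3,2-dioxaborolan-2-yl)phenyl]ethan-1-one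
Product: 4 1,1'-(4,4'-dihydroxy-2,2'-dimethyl-[1,1'-biphenyl]-3,3'-diyl)bis(ethan-1-one)
Conditions: Pd(OAc)2 (3 mol %), SPhos (6 mol %), K3PO4 (4 equiv), 1,4-dioxane/H2O, 80 °C
Reagents that add atoms: none
Why: Suzuki–Miyaura cross-coupling of the aryl iodide with the aryl pinacol boronate joins one molecule of each at C4–C4'; free phenols are carried as phenolates and a dialkylbiarylphosphine ligand copes with one ortho methyl group on each ring.

Step 4
Reactants: 4 1,1'-(4,4'-dihydroxy-2,2'-dimethyl-[1,1'-biphenyl]-3,3'-diyl)bis(ethan-1-one)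
Product: 5 1,1'-(5,5'-dibromo-4,4'-dihydroxy-2,2'-dimethyl-[1,1'-biphenyl]-3,3'-diyl)bis(ethan-1-one)
Conditions: NBS (2.1 equiv), i-Pr2NH (10 mol %), CH2Cl2, 0 °C
Reagents that add atoms: N-bromosuccinimide, O=C1CCC(=O)N1Br
Why: Amine-mediated electrophilic bromination of phenols is ortho selective, and the only free position ortho or para to each hydroxyl group is the one that becomes C8a.

Step 5
Reactants: 6 methyl 3-oxobutanoate
Product: 7 methyl (E)-3-(trimethylsilyloxy)but-2-enoate (either geometry serves)
Conditions: Me3SiCl, Et3N, hexane, rt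
Reagents that add atoms: chlorotrimethylsilane, C[Si](C)(C)Cl
Why: O-silylation of the enol of a β-keto ester under soft enolization gives the silyl enol ether.

Step 6
Reactants: 7 methyl (E)-3-(trimethylsilyloxy)but-2-enoate
Product: 9 (Z)-1-methoxy-1,3-bis(trimethylsilyloxy)buta-1,3-diene, via lithium dienolate 8 (not isolated)
Conditions: LiN(i-Pr)2, THF, −78 °C; then Me3SiCl, −78 to 0 °C
Reagents that add atoms: chlorotrimethylsilane, C[Si](C)(C)Cl
Why: Kinetic γ-deprotonation of the silyloxy enoate and O-silylation of the resulting dienolate is the standard preparation of this 1,3-bis(silyloxy) diene.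

Step 7
Reactants: 5 1,1'-(5,5'-dibromo-4,4'-dihydroxy-2,2'-dimethyl-[1,1'-biphenyl]-3,3'-diyl)bis(ethan-1-one)
Product: 10 (E)-3,3'-diacetyl-5,5'-dibromo-2,2'-dimethyl-[1,1'-bi(cyclohexa-2,5-dien-1-ylidene)]-4,4'-dione (drawn as E; the Z isomer would serve equally)
Conditions: PbO2 (activated, excess), 4 Å molecular sieves, CH2Cl2, rt, dark; filtered through Celite and used at once
Reagents that add atoms: none
Why: Two-electron oxidation of a 4,4'-biphenol to its diphenoquinone by lead dioxide is a standard transformation, and an oxidant this strong is chosen because the acetyl groups raise the potential of the biphenol.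

Step 8
Reactants: 10 (E)-3,3'-diacetyl-5,5'-dibromo-2,2'-dimethyl-[1,1'-bi(cyclohexa-2,5-dien-1-ylidene)]-4,4'-dione; 9 (Z)-1-methoxy-1,3-bis(trimethylsilyloxy)buta-1,3-diene (3 equiv)
Product: 13 (E)-3,3'-diacetyl-5,5',7,7'-tetrahydroxy-2,2'-dimethyl-4H,4'H-[1,1'-binaphthalenylidene]-4,4'-dione, via bis-cycloadduct 11 (not isolated), via tetrakis(trimethylsilyl) ether 12 (not isolated)
Conditions: 9 (3 equiv), toluene, −40 °C to rt; then 1 M HCl, THF, rt
Reagents that add atoms: none
Why: Proposed new method: each C4a=C8a bond of 10 is the only disubstituted alkene of a cross-conjugated dienone and should take up diene 9 in a concerted, asynchronous [4+2] cycloaddition, so that each ring B closes suprafacially through the bonds C4a–C5 and C8a–C8 to give 11; the closest known reaction type is the bromine-directed Diels–Alder addition of 1,3-dioxygenated butadienes to bromobenzoquinones and bromonaphthoquinones with aromatization by loss of HBr and methanol, which has not been shown on a diphenoquinone. Loss of HBr across C4a–C8a restores the quinoid ring A and loss of methanol from the mixed ketal aromatizes ring B to 12, which the acid treatment desilylates to 13. The cis ring fusions and the ketal carbons of 11 are the only new stereocentres; they follow from suprafacial addition and are all erased, so no stereocontrol is needed and the geometry of the central alkene is merely carried over. The selectivity needed is the orientation of the diene: its nucleophilic CH2 terminus must bond to C4a and its ketene acetal carbon to C8a, so that oxygen ends on C6 and C8. Bromine on C8a is relied on for this as in bromoquinones, since by induction it strengthens the adjacent C1 carbonyl as acceptor toward its β carbon C4a and by lone-pair donation it weakens the distal carbonyl that activates C8a; the inherent bias of a diphenoquinone toward attack next to the carbonyl opposes this, which is why a nonpolar solvent and low temperature are chosen to favour the concerted path over ionic addition. Reaction at other alkenes is excluded because C2=C3 and the central C4=C4' bond are tetrasubstituted, and the excess of 9 takes up the HBr that is set free.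

Step 9
Reactants: 13 (E)-3,3'-diacetyl-5,5',7,7'-tetrahydroxy-2,2'-dimethyl-4H,4'H-[1,1'-binaphthalenylidene]-4,4'-dione
Product: 14 1,1'-(4,4',5,5',7,7'-hexahydroxy-2,2'-dimethyl-[1,1'-binaphthalene]-3,3'-diyl)bis(ethan-1-one) (racemic at the axis), the target
Conditions: Na2S2O4, EtOAc/H2O, rt, under argon
Reagents that add atoms: none
Why: Dithionite reduction of a quinone to its hydroquinone converts the central alkene into the biaryl bond and leaves the aryl ketones untouched.

**Compound list**

1 | 1-(2-hydroxy-6-methylphenyl)ethan-1-one | CC(=O)c1c(C)cccc1O | starting material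
2 | 1-(6-hydroxy-3-iodo-2-methylphenyl)ethan-1-one | CC(=O)c1c(C)c(I)ccc1O | intermediate
3 | 1-[6-hydroxy-2-methyl-3-(4,4,5,5-tetramethyl-1,3,2-dioxaborolan-2-yl)phenyl]ethan-1-one | CC(=O)c1c(C)c(B2OC(C)(C)C(C)(C)O2)ccc1O | intermediate
4 | 1,1'-(4,4'-dihydroxy-2,2'-dimethyl-[1,1'-biphenyl]-3,3'-diyl)bis(ethan-1-one) | CC(=O)c1c(C)c(-c2ccc(O)c(C(C)=O)c2C)ccc1O | intermediate
5 | 1,1'-(5,5'-dibromo-4,4'-dihydroxy-2,2'-dimethyl-[1,1'-biphenyl]-3,3'-diyl)bis(ethan-1-one) | CC(=O)c1c(C)c(-c2cc(Br)c(O)c(C(C)=O)c2C)cc(Br)c1O | intermediate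
6 | methyl 3-oxobutanoate | COC(=O)CC(C)=O | starting material
7 | methyl (E)-3-(trimethylsilyloxy)but-2-enoate | C/C(O[Si](C)(C)C)=C\C(=O)OC | intermediate
8 | lithium (E)-1-methoxy-3-(trimethylsilyloxy)buta-1,3-dien-1-olate (not isolated) | C=C(O[Si](C)(C)C)/C=C(/OC)[O-].[Li+] | intermediate
9 | (Z)-1-methoxy-1,3-bis(trimethylsilyloxy)buta-1,3-diene | C=C(O[Si](C)(C)C)/C=C(/OC)O[Si](C)(C)C | intermediate
10 | (E)-3,3'-diacetyl-5,5'-dibromo-2,2'-dimethyl-[1,1'-bi(cyclohexa-2,5-dien-1-ylidene)]-4,4'-dione | CC(=O)C1=C(C)/C(=C2/C(C)=C(C(C)=O)C(=O)C(Br)=C2)C=C(Br)C1=O | intermediate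
11 | (E)-3,3'-diacetyl-4a,4a'-dibromo-5,5'-dimethoxy-2,2'-dimethyl-5,5',7,7'-tetrakis(trimethylsilyloxy)-4a,4a',5,5',8,8',8a,8a'-octahydro-4H,4'H-[1,1'-binaphthalenylidene]-4,4'-dione, cis ring fusions, one of several diastereomers drawn, ketal carbons unassigned (not isolated) | CC(=O)C1=C(C)/C(=C3/C(C)=C(C(C)=O)C(=O)[C@]4(Br)[C@H]3CC(O[Si](C)(C)C)=CC4(OC)O[Si](C)(C)C)[C@@H]2CC(O[Si](C)(C)C)=CC(OC)(O[Si](C)(C)C)[C@]2(Br)C1=O | intermediate
12 | (E)-3,3'-diacetyl-2,2'-dimethyl-5,5',7,7'-tetrakis(trimethylsilyloxy)-4H,4'H-[1,1'-binaphthalenylidene]-4,4'-dione (not isolated) | CC(=O)C1=C(C)/C(=C2/C(C)=C(C(C)=O)C(=O)c3c(O[Si](C)(C)C)cc(O[Si](C)(C)C)cc23)c2cc(O[Si](C)(C)C)cc(O[Si](C)(C)C)c2C1=O | intermediate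
13 | (E)-3,3'-diacetyl-5,5',7,7'-tetrahydroxy-2,2'-dimethyl-4H,4'H-[1,1'-binaphthalenylidene]-4,4'-dione | CC(=O)C1=C(C)/C(=C2/C(C)=C(C(C)=O)C(=O)c3c(O)cc(O)cc23)c2cc(O)cc(O)c2C1=O | intermediate
14 | 1,1'-(4,4',5,5',7,7'-hexahydroxy-2,2'-dimethyl-[1,1'-binaphthalene]-3,3'-diyl)bis(ethan-1-one), racemic | CC(=O)c1c(C)c(-c2c(C)c(C(C)=O)c(O)c3c(O)cc(O)cc23)c2cc(O)cc(O)c2c1O | target

**Step count**

Total: 9 steps. Longest linear sequence: 7 steps (steps 1, 2, 3, 4, 7, 8, 9); steps 5 and 6 are a two-step branch to the diene.

**Steps most likely to fail**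

Step 8. The diene may add with the opposite orientation, or by conjugate addition and loss of bromide at the bromine-bearing carbon, because in a diphenoquinone the carbon next to the carbonyl is the inherently more electrophilic one. Electron transfer from the electron-rich diene to the strongly oxidizing quinone may also consume both partners. The fallback uses known chemistry, sets out from diene 9 and comes back at target 14; it builds ring A onto a preformed ring B and joins the halves last, so the oxygen pattern is fixed by the arene used. Diene 9 would be heated with methyl but-2-ynoate (toluene, 110 °C; then aq HCl) in a Diels–Alder addition with aromatization to give methyl 2,4-dihydroxy-6-methylbenzoate F1. O-Methylation (Me2SO4, K2CO3, acetone) would give methyl 2,4-dimethoxy-6-methylbenzoate F2. Lateral deprotonation (LiN(i-Pr)2, THF, −78 °C) and addition of (E)-pent-3-en-2-one would bring about a tandem Michael–Dieckmann annulation to racemic 1-(1-hydroxy-6,8-dimethoxy-3-methyl-3,4-dihydronaphthalen-2-yl)ethan-1-one F3. Dehydrogenation with DDQ (1,4-dioxane, reflux) would give 1-(1-hydroxy-6,8-dimethoxy-3-methylnaphthalen-2-yl)ethan-1-one F4. Iodination para to the naphthol hydroxyl (I2, NaHCO3, aq THF) would give 1-(1-hydroxy-4-iodo-6,8-dimethoxy-3-methylnaphthalen-2-yl)ethan-1-one F5. Miyaura borylation of part of F5 (B2pin2, Pd(dppf)Cl2, KOAc, 1,4-dioxane, 85 °C) would give 1-[1-hydroxy-6,8-dimethoxy-3-methyl-4-(4,4,5,5-tetramethyl-1,3,2-dioxaborolan-2-yl)naphthalen-2-yl]ethan-1-one F6. Suzuki–Miyaura coupling of F6 with the remaining F5 (Pd(OAc)2, SPhos, K3PO4, 1,4-dioxane/H2O, 100 °C) would give 1,1'-(4,4'-dihydroxy-5,5',7,7'-tetramethoxy-2,2'-dimethyl-[1,1'-binaphthalene]-3,3'-diyl)bis(ethan-1-one) F7. Cleavage of the four methyl ethers with BBr3 (CH2Cl2, −78 °C to rt) would give 14.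

Step 7. Oxidation on the oxide surface may stop short, or the electrophilic quinone may degrade through the water that is formed or through tautomerization at its methyl and acetyl groups. The fallback sets out from 5 and comes back at 10; it replaces dehydrogenation of the neutral phenol by homogeneous, water-free electron transfer from the preformed bis-phenolate, which is far easier to oxidize. Biphenol 5 would be deprotonated with NaH (2 equiv, THF, 0 °C) to disodium 3,3'-diacetyl-5,5'-dibromo-2,2'-dimethyl-[1,1'-biphenyl]-4,4'-bis(olate) F8. One equivalent of I2 (THF, −40 °C) would then oxidize F8, and filtration from the sodium iodide would leave a solution of 10 for direct use in step 8.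

Step 3. The chelating ortho-acyl phenolates may hold back the palladium catalyst, or protodeboronation of the electron-rich boronate may outrun transmetalation, so that conversion to the biaryl stays low. The fallback sets out from 2 and comes back at 4; it moves the coupling to a protected substrate and to copper. Iodide 2 would be O-methylated (MeI, K2CO3, acetone) to 1-(3-iodo-6-methoxy-2-methylphenyl)ethan-1-one F9. Ullmann homocoupling with copper powder (DMF, 150 °C) would give 1,1'-(4,4'-dimethoxy-2,2'-dimethyl-[1,1'-biphenyl]-3,3'-diyl)bis(ethan-1-one) F10. BCl3 (CH2Cl2, 0 °C) would cleave the two methyl ethers, which are activated by the ortho acetyl groups, to give 4.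

**Further compounds**

F1 | step 8 | methyl 2,4-dihydroxy-6-methylbenzoate | COC(=O)c1c(C)cc(O)cc1O
F2 | step 8 | methyl 2,4-dimethoxy-6-methylbenzoate | COC(=O)c1c(C)cc(OC)cc1OC
F3 | step 8 | 1-(1-hydroxy-6,8-dimethoxy-3-methyl-3,4-dihydronaphthalen-2-yl)ethan-1-one, racemic | CC(=O)C1=C(O)c2c(OC)cc(OC)cc2CC1C
F4 | step 8 | 1-(1-hydroxy-6,8-dimethoxy-3-methylnaphthalen-2-yl)ethan-1-one | CC(=O)c1c(C)cc2cc(OC)cc(OC)c2c1O
F5 | step 8 | 1-(1-hydroxy-4-iodo-6,8-dimethoxy-3-methylnaphthalen-2-yl)ethan-1-one | CC(=O)c1c(C)c(I)c2cc(OC)cc(OC)c2c1O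
F6 | step 8 | 1-[1-hydroxy-6,8-dimethoxy-3-methyl-4-(4,4,5,5-tetramethyl-1,3,2-dioxaborolan-2-yl)naphthalen-2-yl]ethan-1-one | CC(=O)c1c(C)c(B3OC(C)(C)C(C)(C)O3)c2cc(OC)cc(OC)c2c1O
F7 | step 8 | 1,1'-(4,4'-dihydroxy-5,5',7,7'-tetramethoxy-2,2'-dimethyl-[1,1'-binaphthalene]-3,3'-diyl)bis(ethan-1-one), racemic | CC(=O)c1c(C)c(-c2c(C)c(C(C)=O)c(O)c3c(OC)cc(OC)cc23)c2cc(OC)cc(OC)c2c1O
F8 | step 7 | disodium 3,3'-diacetyl-5,5'-dibromo-2,2'-dimethyl-[1,1'-biphenyl]-4,4'-bis(olate) | CC(=O)c1c(C)c(-c2cc(Br)c([O-])c(C(C)=O)c2C)cc(Br)c1[O-].[Na+].[Na+]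
F9 | step 3 | 1-(3-iodo-6-methoxy-2-methylphenyl)ethan-1-one | CC(=O)c1c(C)c(I)ccc1OC
F10 | step 3 | 1,1'-(4,4'-dimethoxy-2,2'-dimethyl-[1,1'-biphenyl]-3,3'-diyl)bis(ethan-1-one) | CC(=O)c1c(C)c(-c2ccc(OC)c(C(C)=O)c2C)ccc1OC
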